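# Proposed synthesis of CNP0265071.1 (menaquinone-9 with the second and third isoprene units saturated)

Side-chain carbons are numbered C1′ to C36′ starting at the quinone.

## Analysis of the target

The target (C56H84O2) is a 2-methyl-1,4-naphthoquinone (benzo ring A, quinone ring B) whose C3 carries a nonaprenyl chain in which the second and third isoprene units (C5′ to C12′) are saturated. The chain has seven olefins: C2′=C3′ and the five at C14′, C18′, C22′, C26′ and C30′ are E-trisubstituted, and C34′=C35′ is an isopropylidene. The only stereocentres are the methyl-bearing C7′ (R) and C11′ (S). They are 1,5-related and have the same spatial sense as in the phytyl chain of vitamin K1; C11′ is S only because the C14′ olefin raises the CIP rank of the C12′ branch. No heteroatom lies within four bonds of either centre, so substrate control is not available, and epimers of such oils cannot be separated. The sensitive groups are the quinone (reductants, nucleophiles, base, light), the allyl-quinone unit C1′ to C3′ (E/Z loss through allyl cations), and the 1,5-polyene (acid-induced cyclisation, olefin migration). The hard points are three: joining a C44 chain to C3 of ring B with clean E geometry at C2′=C3′, saturating exactly two of nine isoprene units with absolute control, and keeping six E olefins intact. The route is built on one feature: the C2′=C3′ olefin carries the C3′ methyl and sits one methylene (C1′) from ring B, so a terminal alkyne C2′≡C3′ is a latent form of the whole chain–quinone junction. In addition, C2′ to C12′ with the two branch methyls is the carbon skeleton of (E)-geranylacetone, with C3′ as its carbonyl carbon, C12′ as its E-terminal methyl, and C7′ and C11′ as two of its sp2 carbons.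

## Retrosynthetic reasoning

**24 to 22 and 2.** The last step cuts two bonds at the junction, C1′–C2′ and C3′–CH3, and not the aryl–C1′ bond. This leaves the terminal alkyne 22 and the chloromethyl quinone 2. Forward, a syn-methylmetalation of the alkyne must set the 2′E geometry, and the resulting alkenylmetal 23 must be coupled at the benzylic carbon of 2. What is gained: the quinone enters unprotected at its final oxidation level, no allyl cation is ever formed next to ring B, and the C43 chain is joined in the final operation.

**22 to 20 to 19.** The alkyne carbons C2′ and C3′ are the methyl and carbonyl carbons of methyl ketone 20, so 22 follows from 20 by enol-phosphate elimination. Ketone 20 is stored as dioxolane 19 while organometallic chemistry is done elsewhere in the chain.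

**19 to 7 and 17.** The chain is cut at C12′–C13′, the border between the saturated dyad and the unsaturated tail. This is an sp3–sp3 bond next to an allylic position, so it can be formed by copper-catalysed substitution of the primary allylic acetate 17 with Grignard reagent 18, made from bromide 7. Cutting here places both stereocentres in a small C13 piece and all tail olefins in an achiral C30 piece. Neither stereocentre is touched in the union, because C11′ is only β to the reacting carbon.

**7 to 6 to 5 to 4 to 3.** Bromide 7 comes from alcohol 6. Both stereocentres of 6 are traced back together to the two E-trisubstituted olefins of diene 5. These two olefins have the same substitution pattern and the same orientation along the chain, so one enantiomer of an iridium N,P hydrogenation catalyst should add hydrogen to the same face of both. That is exactly the like-sense 1,5-dimethyl array required. Diene 5 comes from allylic oxidation of the E-terminal methyl of ketal 4, and 4 from commercial (E)-geranylacetone 3. Thus 3 supplies C2′ to C12′, both branch methyls and both prochiral carbons.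

**17 to 16 to 14 to 12 and 10.** The hexaprenyl acetate 17 is cut at the allyl–allyl bond C24′–C25′ into two farnesyl units. Forward, lithiated sulfone 13 (from sulfone 12, itself from bromide 11) is alkylated with the ω-bromide 10; 10 comes from commercial acetate 8 through ω-alcohol 9. Reductive removal of the sulfonyl group from 14 (through 15) gives all-E alcohol 16, which is acetylated. All five stereogenic olefins of the tail are bought or are set by the E-selective allylic oxidation.

**2 to 1.** The electrophile 2 is menadione 1 with a chloromethyl group at the only free position of ring B.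

## Alternatives that were turned down

**Alternative 1:** the textbook disconnection of the C3–C1′ bond. Menadiol A2 (from 1 by reduction) would be alkylated with the C45 allylic alcohol A1 in a Lewis-acid-mediated Friedel–Crafts reaction, and oxidation would give 24. It was turned down for three reasons. First, the reaction runs through an allyl cation at C1′–C3′, which erodes the 2′E geometry and also alkylates C2 and oxygen. Second, a strong Lewis acid is applied to a chain with six further trisubstituted olefins, which invites cation–olefin cyclisation. Third, A1 would itself have to be made from 20 by a carbonyl olefination with weak E/Z control plus a reduction, which costs more steps than the present endgame and needs an isomer separation on a waxy C45 oil.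

**Alternative 2:** construction of ring B. A benzannulation of the chromium carbene A4, (CO)5Cr=C(OMe)Ph, with the skipped enyne A3 (Dötz reaction) followed by oxidative work-up would give 24; the regiochemistry of alkyne insertion is irrelevant after oxidation. It was turned down because ring B is not the hard part of this target: it is bought ready-made in 1. In addition, A3 would have to be made from alkenylalane 23 and a propargylic electrophile (SN2/SN2′ ambiguity), so the alkyne route is needed anyway and then lengthened. The step uses stoichiometric chromium, and dialkyl alkynes are the weaker substrate class for this benzannulation.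

**Alternative 3:** the biomimetic order of events. Fully unsaturated menaquinone-9 A6 would be assembled quickly from commercial solanesol A5 by the same alkyne endgame with 2, and the C6′=C7′ and C10′=C11′ olefins would then be hydrogenated asymmetrically, as the reductase does in the cell. It was turned down because no chemical catalyst can tell these two olefins from the five at C14′ to C30′, which have identical local structure. Hydrogenation would be statistical over seven sites and would also reduce the quinone. The step count is very attractive, but the key step has no defensible selectivity.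

Key step: step 15

**Remarks on the chemistry (assumptions):**
- Commercial (E)-geranylacetone 3, (E,E)-farnesyl acetate 8 and (E,E)-farnesyl bromide 11 are taken as isomerically pure; any Z isomer would be carried through as a stereoisomer.
- In step 4 the ligand enantiomer is the one that gives (2S,6R)-6; it is fixed by a trial run on 5.

## Route

Step 1
Reactants: 1 2-methylnaphthalene-1,4-dione (menadione)
Product: 2 2-(chloromethyl)-3-methylnaphthalene-1,4-dione
Conditions: 37% aq. HCHO, HCl (g), AcOH, rt
Reagents that add atoms: formaldehyde, C=O; hydrogen chloride, Cl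
Why: Acid-promoted chloromethylation (hydroxymethylation then chloride substitution) occurs at C3, the only unsubstituted position of ring B. The quinone oxidation level is kept, so no redox or protecting-group step is needed later.

Step 2
Reactants: 3 (5E)-6,10-dimethylundeca-5,9-dien-2-one ((E)-geranylacetone)
Product: 4 2-[(3E)-4,8-dimethylnona-3,7-dien-1-yl]-2-methyl-1,3-dioxolane
Conditions: HOCH2CH2OH, PPTS (cat.), benzene, reflux, Dean–Stark
Reagents that add atoms: ethylene glycol, OCCO
Why: Acid-catalysed ketalisation with azeotropic removal of water. The dioxolane masks C3′ against the Grignard chemistry of step 12 and gives a well-behaved hydrogenation substrate.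

Step 3
Reactants: 4 2-[(3E)-4,8-dimethylnona-3,7-dien-1-yl]-2-methyl-1,3-dioxolane
Product: 5 (2E,6E)-2,6-dimethyl-9-(2-methyl-1,3-dioxolan-2-yl)nona-2,6-dien-1-ol
Conditions: SeO2 (0.2 equiv), t-BuOOH (3 equiv), CH2Cl2, 0 °C to rt, stopped at partial conversion
Reagents that add atoms: tert-butyl hydroperoxide (oxygen source, relayed by catalytic SeO2), CC(C)(C)OO
Why: SeO2 allylic oxidation (ene reaction then [2,3]-sigmatropic shift) hydroxylates the E methyl of the terminal isopropylidene, the most accessible olefin, and so fixes the 2E geometry. Partial conversion limits enal formation and attack at the internal olefin.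

Step 4
Reactants: 5 (2E,6E)-2,6-dimethyl-9-(2-methyl-1,3-dioxolan-2-yl)nona-2,6-dien-1-ol
Product: 6 (2S,6R)-2,6-dimethyl-9-(2-methyl-1,3-dioxolan-2-yl)nonan-1-ol
Conditions: H2 (50 bar), [Ir(cod)(L)][B(C6H3(CF3)2)4] (1 mol %), CH2Cl2, rt; L = one enantiomer of a 2-aryl-8-(di-tert-butylphosphinooxy)-5,6,7,8-tetrahydroquinoline
Reagents that add atoms: none
Why: Iridium N,P-catalysed asymmetric hydrogenation of E-trisubstituted olefins. Both olefins of 5 have the same substitution pattern in the same orientation along the chain, so one catalyst enantiomer should add H2 to the same face of each and set C2 (later C11′) and C6 (later C7′) together under catalyst control. Ketal and hydroxyl are inert.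

Step 5
Reactants: 6 (2S,6R)-2,6-dimethyl-9-(2-methyl-1,3-dioxolan-2-yl)nonan-1-ol
Product: 7 2-[(4R,8S)-9-bromo-4,8-dimethylnonyl]-2-methyl-1,3-dioxolane
Conditions: CBr4, PPh3, 2,6-lutidine (cat.), CH2Cl2, 0 °C
Reagents that add atoms: carbon tetrabromide, BrC(Br)(Br)Br
Why: Appel bromination of a primary alcohol under neutral conditions. The ketal survives, and the adjacent stereocentre is not involved in the SN2 displacement at CH2.

Step 6
Reactants: 8 (2E,6E)-3,7,11-trimethyldodeca-2,6,10-trien-1-yl acetate ((E,E)-farnesyl acetate)
Product: 9 (2E,6E,10E)-12-hydroxy-3,7,11-trimethyldodeca-2,6,10-trien-1-yl acetate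
Conditions: SeO2 (0.2 equiv), t-BuOOH (3 equiv), salicylic acid (cat.), CH2Cl2, 0 °C to rt, stopped at partial conversion
Reagents that add atoms: tert-butyl hydroperoxide (oxygen source, relayed by catalytic SeO2), CC(C)(C)OO
Why: The same E-selective SeO2 allylic oxidation at the terminal isopropylidene. The acetate deactivates the C2 olefin, and the terminal olefin is the most accessible of the other two.

Step 7
Reactants: 9 (2E,6E,10E)-12-hydroxy-3,7,11-trimethyldodeca-2,6,10-trien-1-yl acetate
Product: 10 (2E,6E,10E)-12-bromo-3,7,11-trimethyldodeca-2,6,10-trien-1-yl acetate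
Conditions: CBr4, PPh3, CH2Cl2, −20 to 0 °C
Reagents that add atoms: carbon tetrabromide, BrC(Br)(Br)Br
Why: Appel bromination of a primary allylic alcohol gives the primary allylic bromide without allylic transposition. The acetate is untouched.

Step 8
Reactants: 11 (2E,6E)-1-bromo-3,7,11-trimethyldodeca-2,6,10-triene ((E,E)-farnesyl bromide)
Product: 12 1-methyl-4-{[(2E,6E)-3,7,11-trimethyldodeca-2,6,10-trien-1-yl]sulfonyl}benzene ((E,E)-farnesyl p-tolyl sulfone)
Conditions: p-TolSO2Na, DMF, rt
Reagents that add atoms: sodium 4-methylbenzenesulfinate, [Na+].[O-]S(=O)c1ccc(C)cc1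
Why: SN2 S-alkylation of the sulfinate at the primary allylic bromide with retention of the 2E geometry.

Step 9
Reactants: 12 (E,E)-farnesyl p-tolyl sulfone; 10 (2E,6E,10E)-12-bromo-3,7,11-trimethyldodeca-2,6,10-trien-1-yl acetate
Product: 14 (2E,6E,10E,14E,18E)-3,7,11,15,19,23-hexamethyl-13-(4-methylbenzenesulfonyl)tetracosa-2,6,10,14,18,22-hexaen-1-yl acetate (racemic at C13), via lithiated sulfone 13 (not isolated)
Conditions: n-BuLi (1.0 equiv), THF/DMPU, −78 °C; then 10, −78 to −40 °C
Reagents that add atoms: none
Why: Alkylation of a sulfone-stabilised allyl anion (Biellmann-type head-to-tail prenyl coupling). The soft anion should attack the primary allylic bromide by SN2 at −78 °C much faster than it adds to the acetate, and no olefin geometry is touched. The new sulfonyl-bearing centre is removed in step 10.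

Step 10
Reactants: 14 (2E,6E,10E,14E,18E)-3,7,11,15,19,23-hexamethyl-13-(4-methylbenzenesulfonyl)tetracosa-2,6,10,14,18,22-hexaen-1-yl acetate
Product: 16 (2E,6E,10E,14E,18E)-3,7,11,15,19,23-hexamethyltetracosa-2,6,10,14,18,22-hexaen-1-ol (all-E-hexaprenol), via hydroxy sulfone 15 (not isolated)
Conditions: LiEt3BH (excess), THF, 0 °C; then Pd(dppp)Cl2 (5 mol %), 0 °C to rt
Reagents that add atoms: none
Why: LiEt3BH first cleaves the acetate, so no allylic ester is left for palladium to ionise. Palladium-catalysed hydride substitution of the allylic sulfone then proceeds through a π-allylpalladium intermediate, with hydride delivered to the less substituted terminus, which should leave the E-trisubstituted olefin in place.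

Step 11
Reactants: 16 all-E-hexaprenol
Product: 17 (2E,6E,10E,14E,18E)-3,7,11,15,19,23-hexamethyltetracosa-2,6,10,14,18,22-hexaen-1-yl acetate
Conditions: Ac2O, pyridine, DMAP (cat.), CH2Cl2, 0 °C to rt
Reagents that add atoms: acetic anhydride, CC(=O)OC(C)=O
Why: Standard acylation of a primary allylic alcohol. The acetate is a storable leaving group for the copper-catalysed union.

Step 12
Reactants: 7 2-[(4R,8S)-9-bromo-4,8-dimethylnonyl]-2-methyl-1,3-dioxolane; 17 all-E-hexaprenyl acetate
Product: 19 2-methyl-2-[(4R,8S,11E,15E,19E,23E,27E)-4,8,12,16,20,24,28,32-octamethyltritriaconta-11,15,19,23,27,31-hexaen-1-yl]-1,3-dioxolane, via Grignard reagent 18 (not isolated)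
Conditions: Mg, THF, 40 °C; then 17, Li2CuCl4 (3 mol %), THF, −78 to 0 °C
Reagents that add atoms: none
Why: Copper-catalysed substitution of a primary allylic acetate by a primary alkyl Grignard reagent (Fouquet–Schlosser type). Attack at the γ-carbon would create a quaternary centre, so the bond should form at C13′ with retention of the 14′E geometry. The dioxolane is inert, and C11′ is not involved.

Step 13
Reactants: 19 2-methyl-2-[(4R,8S,11E,15E,19E,23E,27E)-4,8,12,16,20,24,28,32-octamethyltritriaconta-11,15,19,23,27,31-hexaen-1-yl]-1,3-dioxolane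
Product: 20 (6R,10S,13E,17E,21E,25E,29E)-6,10,14,18,22,26,30,34-octamethylpentatriaconta-13,17,21,25,29,33-hexaen-2-one
Conditions: 1 M aq. HCl, THF, rt
Reagents that add atoms: water, O
Why: Mild hydrolysis of the dioxolane. Dilute aqueous acid at room temperature should not protonate the isolated trisubstituted olefins.

Step 14
Reactants: 20 (6R,10S,13E,17E,21E,25E,29E)-6,10,14,18,22,26,30,34-octamethylpentatriaconta-13,17,21,25,29,33-hexaen-2-one
Product: 22 (6R,10S,13E,17E,21E,25E,29E)-6,10,14,18,22,26,30,34-octamethylpentatriaconta-13,17,21,25,29,33-hexaen-1-yne, via enol phosphate 21 (not isolated)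
Conditions: LDA (1.1 equiv), THF, −78 °C; ClP(O)(OEt)2, −78 °C to rt; LDA (2.3 equiv), −78 °C to rt; aq. NH4Cl
Reagents that add atoms: none
Why: Kinetic deprotonation of the methyl ketone at the methyl group gives the terminal enolate, which is trapped as the enol phosphate. β-Elimination with excess LDA then gives the terminal alkyne after protonation (methyl ketone to alkyne conversion via the enol phosphate). No other C–H of the chain is acidic enough to react.

Step 15
Reactants: 22 (6R,10S,13E,17E,21E,25E,29E)-6,10,14,18,22,26,30,34-octamethylpentatriaconta-13,17,21,25,29,33-hexaen-1-yne; 2 2-(chloromethyl)-3-methylnaphthalene-1,4-dione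
Product: 24 2-methyl-3-[(2E,7R,11S,14E,18E,22E,26E,30E)-3,7,11,15,19,23,27,31,35-nonamethylhexatriaconta-2,14,18,22,26,30,34-heptaen-1-yl]naphthalene-1,4-dione, via alkenylalane 23 (not isolated)
Conditions: AlMe3 (2 equiv), Cp2ZrCl2 (0.25 equiv), ClCH2CH2Cl, 0 °C to rt; volatiles removed in vacuo; then 2, NiCl2(PPh3)2 (3 mol %)/n-BuLi (6 mol %), THF, −20 °C to rt; dilute aq. HCl work-up; light excluded
Reagents that add atoms: trimethylaluminium, C[Al](C)C
Why: Zirconium-catalysed carboalumination (Negishi) adds CH3–Al syn across the terminal alkyne with the methyl at the internal carbon C3′, so in alkenylalane 23 the C4′ chain and aluminium are trans, which is the 2′E geometry. Without isolation, zerovalent nickel (from NiCl2(PPh3)2 and n-BuLi) inserts into the benzylic C–Cl bond of 2, the alkenyl group passes from aluminium to nickel with retention, and reductive elimination forms the C1′–C2′ bond. The closest known reaction type is the nickel-catalysed coupling of alkenylalanes with chloromethylated para-quinones used for prenylated quinones. No ring is closed and no sp3 stereocentre is formed; the only new stereogenic element is the C2′=C3′ olefin, which is controlled by the syn-addition and the stereoretentive transmetalation. Three selectivities are needed: methyl delivery to C3′, secured by the terminal alkyne; reaction at the alkyne and not at the six trisubstituted olefins, secured because unactivated internal olefins are not carboaluminated under these conditions; and coupling at the chloromethyl carbon in preference to carbonyl addition, secured by fast oxidative addition into the activated C–Cl bond at −20 °C and by removal of excess AlMe3 before the coupling. C7′ and C11′ are remote and cannot epimerise.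

## Compound list

1 | 2-methylnaphthalene-1,4-dione (menadione) | CC1=CC(=O)c2ccccc2C1=O | starting material
2 | 2-(chloromethyl)-3-methylnaphthalene-1,4-dione | CC1=C(CCl)C(=O)c2ccccc2C1=O | intermediate
3 | (5E)-6,10-dimethylundeca-5,9-dien-2-one ((E)-geranylacetone) | CC(C)=CCC/C(C)=C/CCC(C)=O | starting material
4 | 2-[(3E)-4,8-dimethylnona-3,7-dien-1-yl]-2-methyl-1,3-dioxolane | CC(C)=CCC/C(C)=C/CCC1(C)OCCO1 | intermediate
5 | (2E,6E)-2,6-dimethyl-9-(2-methyl-1,3-dioxolan-2-yl)nona-2,6-dien-1-ol | OC/C(C)=C/CC/C(C)=C/CCC1(C)OCCO1 | intermediate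
6 | (2S,6R)-2,6-dimethyl-9-(2-methyl-1,3-dioxolan-2-yl)nonan-1-ol | OC[C@@H](C)CCC[C@@H](C)CCCC1(C)OCCO1 | intermediate
7 | 2-[(4R,8S)-9-bromo-4,8-dimethylnonyl]-2-methyl-1,3-dioxolane | BrC[C@@H](C)CCC[C@@H](C)CCCC1(C)OCCO1 | intermediate
8 | (2E,6E)-3,7,11-trimethyldodeca-2,6,10-trien-1-yl acetate ((E,E)-farnesyl acetate) | CC(C)=CCC/C(C)=C/CC/C(C)=C/COC(C)=O | starting material
9 | (2E,6E,10E)-12-hydroxy-3,7,11-trimethyldodeca-2,6,10-trien-1-yl acetate | OC/C(C)=C/CC/C(C)=C/CC/C(C)=C/COC(C)=O | intermediate
10 | (2E,6E,10E)-12-bromo-3,7,11-trimethyldodeca-2,6,10-trien-1-yl acetate | BrC/C(C)=C/CC/C(C)=C/CC/C(C)=C/COC(C)=O | intermediate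
11 | (2E,6E)-1-bromo-3,7,11-trimethyldodeca-2,6,10-triene ((E,E)-farnesyl bromide) | CC(C)=CCC/C(C)=C/CC/C(C)=C/CBr | starting material
12 | 1-methyl-4-{[(2E,6E)-3,7,11-trimethyldodeca-2,6,10-trien-1-yl]sulfonyl}benzene | CC(C)=CCC/C(C)=C/CC/C(C)=C/CS(=O)(=O)c1ccc(C)cc1 | intermediate
13 | α-lithio derivative of sulfone 12 | CC(C)=CCC/C(C)=C/CC/C(C)=C/C([Li])S(=O)(=O)c1ccc(C)cc1 | intermediate (not isolated)
14 | (2E,6E,10E,14E,18E)-3,7,11,15,19,23-hexamethyl-13-(4-methylbenzenesulfonyl)tetracosa-2,6,10,14,18,22-hexaen-1-yl acetate (racemic at C13) | CC(C)=CCC/C(C)=C/CC/C(C)=C/C(C/C(C)=C/CC/C(C)=C/CC/C(C)=C/COC(C)=O)S(=O)(=O)c1ccc(C)cc1 | intermediate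
15 | (2E,6E,10E,14E,18E)-3,7,11,15,19,23-hexamethyl-13-(4-methylbenzenesulfonyl)tetracosa-2,6,10,14,18,22-hexaen-1-ol | CC(C)=CCC/C(C)=C/CC/C(C)=C/C(C/C(C)=C/CC/C(C)=C/CC/C(C)=C/CO)S(=O)(=O)c1ccc(C)cc1 | intermediate (not isolated)
16 | (2E,6E,10E,14E,18E)-3,7,11,15,19,23-hexamethyltetracosa-2,6,10,14,18,22-hexaen-1-ol (all-E-hexaprenol) | CC(C)=CCC/C(C)=C/CC/C(C)=C/CC/C(C)=C/CC/C(C)=C/CC/C(C)=C/CO | intermediate
17 | (2E,6E,10E,14E,18E)-3,7,11,15,19,23-hexamethyltetracosa-2,6,10,14,18,22-hexaen-1-yl acetate | CC(C)=CCC/C(C)=C/CC/C(C)=C/CC/C(C)=C/CC/C(C)=C/CC/C(C)=C/COC(C)=O | intermediate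
18 | [(2S,6R)-2,6-dimethyl-9-(2-methyl-1,3-dioxolan-2-yl)nonyl]magnesium bromide | Br[Mg]C[C@@H](C)CCC[C@@H](C)CCCC1(C)OCCO1 | intermediate (not isolated)
19 | 2-methyl-2-[(4R,8S,11E,15E,19E,23E,27E)-4,8,12,16,20,24,28,32-octamethyltritriaconta-11,15,19,23,27,31-hexaen-1-yl]-1,3-dioxolane | CC(C)=CCC/C(C)=C/CC/C(C)=C/CC/C(C)=C/CC/C(C)=C/CC/C(C)=C/CC[C@@H](C)CCC[C@@H](C)CCCC1(C)OCCO1 | intermediate
20 | (6R,10S,13E,17E,21E,25E,29E)-6,10,14,18,22,26,30,34-octamethylpentatriaconta-13,17,21,25,29,33-hexaen-2-one | CC(C)=CCC/C(C)=C/CC/C(C)=C/CC/C(C)=C/CC/C(C)=C/CC/C(C)=C/CC[C@@H](C)CCC[C@@H](C)CCCC(C)=O | intermediate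
21 | diethyl (6R,10S,13E,17E,21E,25E,29E)-6,10,14,18,22,26,30,34-octamethylpentatriaconta-1,13,17,21,25,29,33-heptaen-2-yl phosphate | CC(C)=CCC/C(C)=C/CC/C(C)=C/CC/C(C)=C/CC/C(C)=C/CC/C(C)=C/CC[C@@H](C)CCC[C@@H](C)CCCC(=C)OP(=O)(OCC)OCC | intermediate (not isolated)
22 | (6R,10S,13E,17E,21E,25E,29E)-6,10,14,18,22,26,30,34-octamethylpentatriaconta-13,17,21,25,29,33-hexaen-1-yne | CC(C)=CCC/C(C)=C/CC/C(C)=C/CC/C(C)=C/CC/C(C)=C/CC/C(C)=C/CC[C@@H](C)CCC[C@@H](C)CCCC#C | intermediate
23 | dimethyl[(1E,6R,10S,13E,17E,21E,25E,29E)-2,6,10,14,18,22,26,30,34-nonamethylpentatriaconta-1,13,17,21,25,29,33-heptaen-1-yl]alumane | CC(C)=CCC/C(C)=C/CC/C(C)=C/CC/C(C)=C/CC/C(C)=C/CC/C(C)=C/CC[C@@H](C)CCC[C@@H](C)CCC/C(C)=C/[Al](C)C | intermediate (not isolated)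
24 | 2-methyl-3-[(2E,7R,11S,14E,18E,22E,26E,30E)-3,7,11,15,19,23,27,31,35-nonamethylhexatriaconta-2,14,18,22,26,30,34-heptaen-1-yl]naphthalene-1,4-dione | CC(C)=CCC/C(C)=C/CC/C(C)=C/CC/C(C)=C/CC/C(C)=C/CC/C(C)=C/CC[C@@H](C)CCC[C@@H](C)CCC/C(C)=C/CC1=C(C)C(=O)c2ccccc2C1=O | target

## Step count and risk

Total step count: 15.
Longest linear sequence: 9 steps (steps 6, 7, 9, 10, 11, 12, 13, 14, 15, from 8 to 24). The dyad branch from 3 is 8 steps; steps 1 and 8 are one-step side branches.

**Step 15 (key step).** The most likely failures are addition of the alkenylalane or of residual methylaluminium species to the quinone carbonyls, electron transfer to the quinone, transfer of methyl instead of alkenyl to the benzylic carbon, and incomplete carboalumination of a waxy C43 substrate. The fallback takes the quinone out of the coupling; it sets out from 22 (and from 1 for the aromatic partner) and comes back at 24. Reductive methylation of 1 (Na2S2O4, then Me2SO4/KOH) would give 1,4-dimethoxy-2-methylnaphthalene F1, and chloromethylation (paraformaldehyde, HCl, AcOH) would give 2-(chloromethyl)-1,4-dimethoxy-3-methylnaphthalene F2. Alkenylalane 23, made from 22 as in step 15, would be coupled with F2 under Pd(PPh3)4 catalysis (zerovalent palladium, alkenylalane–benzyl halide coupling) to give the hydroquinone dimethyl ether F3. Oxidative demethylation of F3 with (NH4)2Ce(NO3)6 in MeCN/H2O at 0 °C would give 24.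

**Step 4.** The most likely failure is poor facial selectivity at the hydroxymethyl-substituted olefin, because the free hydroxyl can bind iridium and override the steric model, or acid-induced isomerisation of the allylic alcohol before reduction. Any C11′ epimer would then be carried on inseparably. The fallback sets the two centres one at a time with two different control elements; it sets out from 5 and comes back at 6. Oxidation with MnO2 would give the enal F4, and NaClO2/NaH2PO4/2-methylbut-2-ene would give the dienoic acid F5. Carboxylate-directed hydrogenation with Ru(OAc)2[(S)-H8-BINAP] (H2, MeOH, Et3N) reduces only the conjugated olefin and would give the (2S)-acid F6; the ligand enantiomer is chosen by analogy with simple (E)-2-methylalk-2-enoic acids and confirmed on a model, and the acid can be enriched as an amine salt. LiAlH4 would give the alcohol F7. Iridium-catalysed hydrogenation of the single remaining unfunctionalised olefin, the substrate class on which these catalysts are most secure, would then give 6.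

**Step 12.** The most likely failures are attack of the Grignard reagent on the acetate carbonyl in competition with the copper-mediated substitution, γ-attack (SN2′) at C15′, and homocoupling during Grignard formation. The fallback reverses the polarity of the union; it sets out from 16 and 7 and comes back at 19. PBr3 (Et2O, 0 °C) would convert 16 into all-E-hexaprenyl bromide F8, and p-TolSO2Na in DMF would give all-E-hexaprenyl p-tolyl sulfone F9. Deprotonation of F9 (n-BuLi, THF/DMPU, −78 °C) and alkylation with bromide 7 would give the coupled sulfone F10 as a mixture of epimers at the sulfonyl carbon. Desulfonylation with Pd(dppp)Cl2/LiEt3BH, as in step 10, would give 19.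

## Further compounds

F1 | step 15 | 1,4-dimethoxy-2-methylnaphthalene | COc1cc(C)c(OC)c2ccccc12
F2 | step 15 | 2-(chloromethyl)-1,4-dimethoxy-3-methylnaphthalene | COc1c(C)c(CCl)c(OC)c2ccccc12
F3 | step 15 | 1,4-dimethoxy-2-methyl-3-[(2E,7R,11S,14E,18E,22E,26E,30E)-3,7,11,15,19,23,27,31,35-nonamethylhexatriaconta-2,14,18,22,26,30,34-heptaen-1-yl]naphthalene | CC(C)=CCC/C(C)=C/CC/C(C)=C/CC/C(C)=C/CC/C(C)=C/CC/C(C)=C/CC[C@@H](C)CCC[C@@H](C)CCC/C(C)=C/Cc1c(C)c(OC)c2ccccc2c1OC
F4 | step 4 | (2E,6E)-2,6-dimethyl-9-(2-methyl-1,3-dioxolan-2-yl)nona-2,6-dienal | O=C/C(C)=C/CC/C(C)=C/CCC1(C)OCCO1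
F5 | step 4 | (2E,6E)-2,6-dimethyl-9-(2-methyl-1,3-dioxolan-2-yl)nona-2,6-dienoic acid | OC(=O)/C(C)=C/CC/C(C)=C/CCC1(C)OCCO1
F6 | step 4 | (2S,6E)-2,6-dimethyl-9-(2-methyl-1,3-dioxolan-2-yl)non-6-enoic acid | OC(=O)[C@@H](C)CCC/C(C)=C/CCC1(C)OCCO1
F7 | step 4 | (2S,6E)-2,6-dimethyl-9-(2-methyl-1,3-dioxolan-2-yl)non-6-en-1-ol | OC[C@@H](C)CCC/C(C)=C/CCC1(C)OCCO1
F8 | step 12 | (2E,6E,10E,14E,18E)-1-bromo-3,7,11,15,19,23-hexamethyltetracosa-2,6,10,14,18,22-hexaene | CC(C)=CCC/C(C)=C/CC/C(C)=C/CC/C(C)=C/CC/C(C)=C/CC/C(C)=C/CBr
F9 | step 12 | 1-methyl-4-{[(2E,6E,10E,14E,18E)-3,7,11,15,19,23-hexamethyltetracosa-2,6,10,14,18,22-hexaen-1-yl]sulfonyl}benzene | CC(C)=CCC/C(C)=C/CC/C(C)=C/CC/C(C)=C/CC/C(C)=C/CC/C(C)=C/CS(=O)(=O)c1ccc(C)cc1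
F10 | step 12 | 2-methyl-2-[(4R,8S,11E,15E,19E,23E,27E)-4,8,12,16,20,24,28,32-octamethyl-10-(4-methylbenzenesulfonyl)tritriaconta-11,15,19,23,27,31-hexaen-1-yl]-1,3-dioxolane (mixture of C10 epimers) | CC(C)=CCC/C(C)=C/CC/C(C)=C/CC/C(C)=C/CC/C(C)=C/CC/C(C)=C/C(C[C@@H](C)CCC[C@@H](C)CCCC1(C)OCCO1)S(=O)(=O)c1ccc(C)cc1
A1 | alternative 1 | (2E,7R,11S,14E,18E,22E,26E,30E)-3,7,11,15,19,23,27,31,35-nonamethylhexatriaconta-2,14,18,22,26,30,34-heptaen-1-ol | CC(C)=CCC/C(C)=C/CC/C(C)=C/CC/C(C)=C/CC/C(C)=C/CC/C(C)=C/CC[C@@H](C)CCC[C@@H](C)CCC/C(C)=C/CO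
A2 | alternative 1 | 2-methylnaphthalene-1,4-diol (menadiol) | Cc1cc(O)c2ccccc2c1O
A3 | alternative 2 | (5E,10R,14S,17E,21E,25E,29E,33E)-6,10,14,18,22,26,30,34,38-nonamethylnonatriaconta-5,17,21,25,29,33,37-heptaen-2-yne | CC(C)=CCC/C(C)=C/CC/C(C)=C/CC/C(C)=C/CC/C(C)=C/CC/C(C)=C/CC[C@@H](C)CCC[C@@H](C)CCC/C(C)=C/CC#CC
A4 | alternative 2 | pentacarbonyl[methoxy(phenyl)methylidene]chromium, (CO)5Cr=C(OMe)Ph | COC(c1ccccc1)=[Cr](=C=O)(=C=O)(=C=O)(=C=O)=C=O
A5 | alternative 3 | (2E,6E,10E,14E,18E,22E,26E,30E)-3,7,11,15,19,23,27,31,35-nonamethylhexatriaconta-2,6,10,14,18,22,26,30,34-nonaen-1-ol (solanesol) | CC(C)=CCC/C(C)=C/CC/C(C)=C/CC/C(C)=C/CC/C(C)=C/CC/C(C)=C/CC/C(C)=C/CC/C(C)=C/CC/C(C)=C/CO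
A6 | alternative 3 | 2-methyl-3-[(2E,6E,10E,14E,18E,22E,26E,30E)-3,7,11,15,19,23,27,31,35-nonamethylhexatriaconta-2,6,10,14,18,22,26,30,34-nonaen-1-yl]naphthalene-1,4-dione (menaquinone-9) | CC(C)=CCC/C(C)=C/CC/C(C)=C/CC/C(C)=C/CC/C(C)=C/CC/C(C)=C/CC/C(C)=C/CC/C(C)=C/CC/C(C)=C/CC1=C(C)C(=O)c2ccccc2C1=O
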